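**Numbering used throughout.** Chroman: O1, C2 (CMe2), C3 (CHOH), C4 (CH2), C4a, C5–C8, C8a; ring A is the benzene ring, ring B the pyran ring. Maleimide (ring C): N1', C2', C3' (carries the CH2), C4' (carries the aryl), C5'. Ring D is the 4-hydroxyphenyl group. Compounds 1–17 are defined in the steps and in the compound list.

## Analysis of the target

Asperimide C (17) is a chroman (rings A and B) whose C7 carries a methylene group leading to C3' of a maleimide (ring C), which in turn bears the 4-hydroxyphenyl ring D on C4'. The only stereocentre is C3 of ring B, a secondary carbinol of S configuration between the quaternary C2 and the benzylic C4. With no second centre to relay from, it has to be set by a chiral reagent. The sensitive groups are the N–H maleimide (a Michael acceptor that opens in base), the free phenol, and the methylene activated by both ring A and the maleimide. The difficulty lies in ring A: O1 is on C8a and C4 on C4a, while the carbon substituent on C7 is meta to O1 and para to C4a. Phenol-directed chemistry on a simple chromanol cannot put a carbon there, and a chromene-forming reaction on a meta-substituted phenol can close at either ortho carbon. The strategy rests on one observation: with a hydroxyl imagined on C5, ring A becomes a 5-substituted resorcinol with a mirror plane through C7 and C4a, and C4a lies between the two oxygens. Either oxygen can then become O1, the extra hydroxyl is deleted afterwards, and the C3=C4 alkene left by the annulation serves to set C3.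

## Retrosynthetic reasoning

**17 from 16.** The last operation only removes protecting groups. The imide N–H, the phenol and the C3 hydroxyl are masked in 16 as an N-Boc imide, an aryl tert-butyl carbonate and a triethylsilyl ether. All three fall to one acid treatment, so the free maleimide never meets base or a nucleophile.

**16 from 14 and 10 (through 15).** The CH2–C3' bond is cut. This divides the molecule into a chiral chroman half and an achiral maleimide half of similar size. The bond joins a benzylic sp3 carbon to an electron-poor vinylic carbon, which suits a palladium-catalysed coupling of the benzylic organozinc 15 with the vinylic bromide 14. Cutting C7–CH2 instead would need a (maleimidyl)methyl electrophile, which is an unstable, γ-acidic allylic halide. Building ring C at the end would put a ring-forming step on the most valuable material.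

**14 from 13, and 13 from 11 and 12.** The aryl–C4' bond is made by mono-arylation of the symmetric dibromide 11 with boronic acid 12, so there is no regiochemistry to control. The two acidic hydrogens of 13 are then masked together in one acylation.

**10 from 9, and 9 from 8.** The benzylic bromide comes from the primary alcohol of diol 8. The two hydroxyls differ sharply: one is primary and benzylic, the other secondary and next to the quaternary C2. Bromination therefore takes the first, and the second is silylated afterwards.

**8 from 7.** The C4–H bond and the CH2OH group both come from hydride. Hydride opens the epoxide at the benzylic C4 (C3 is neopentyl-like and blocked) and reduces the ester in the same operation. The C3–O bond is not touched, so the configuration of 7 at C3 is carried into 8.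

**7 from 6.** The epoxide comes from the C3=C4 alkene of chromene 6, a cyclic cis-alkene conjugated to an arene and so the best substrate class for chiral (salen)manganese oxygen transfer. This step creates the stereocentre.

**6 from 5, and 5 from 4.** The C5–H bond replaces the temporary C5 hydroxyl by way of the aryl triflate and palladium-catalysed hydride transfer. It is done before the epoxidation so that neither the phenol nor palladium chemistry meets the epoxide.

**4 from 1 and 2 (through 3).** The key disconnection cuts C4a–C4 and O1–C2. The symmetric resorcinol 1 and the enal 2 are both commercial. The forward reaction must alkylate the carbon between the two hydroxyls and close the pyran ring through quinone methide 3.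

## Alternatives that were turned down

**Alternative 1:** Ring C is disconnected completely (C3'–C2', C4'–C5' and C5'–N). In the forward direction Ru3(CO)12 would join the 1,3-diarylpropyne A1, 4-methoxybenzyl isocyanate A2 and a carbonyl unit in a carbonylative (2+2+1) annulation to give the protected imide A3.
- For: the maleimide and both its substituents arrive in one step, and no halomaleimide or organozinc chemistry is needed. On bonds formed in the key step (three bonds and a ring from three components) it is stronger than the chosen route.
- Against: it leaves the real problem untouched, because A1 still contains ring A with its meta pattern, and that fragment has to be made by some chromene synthesis anyway. The CH2 of A1 is both benzylic and propargylic, so at the high temperature of the carbonylation isomerisation to an allene competes. The N-(4-methoxybenzyl) group of A3 must be removed from an imide nitrogen by oxidative or strongly acidic means next to an electron-rich phenol.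
- Comparison: the chosen strategy puts its uncertain step first, on two commodity chemicals, and uses a commercial dibromomaleimide with two standard couplings. Alternative 1 puts the uncertainty on the most advanced intermediate.

**Alternative 2:** The C4a–C4 bond of ring B is cut. Ph3PAuNTf2 (or a bulkier biarylphosphine analogue) and an N-oxide oxidant would turn the terminal alkyne of the aryl propargyl ether A4 into an α-oxo gold carbene, which attacks the arene ortho to oxygen and gives the chroman-3-one A5.
- For: C3 arrives as a ketone flanked by a quaternary carbon and a CH2, a good case for catalytic asymmetric reduction. No epoxide and no temporary group are needed, and the bromine on C7 is a handle. On directness of setting C3 it is as strong as or stronger than the chosen route.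
- Against: ring closure can take place at either carbon ortho to the ether oxygen, and only the steric difference caused by the meta bromine decides between them. The bromine also deactivates the arene towards the electrophilic carbene, the tertiary propargylic ether can ionise at the Lewis-acidic gold centre, and over-oxidation of the carbene competes. The bromide must still be turned into the benzylic carbon by a one-carbon homologation, with the C3 oxygen protected on the way.
- Comparison: the chosen strategy secures the position of O1 and C4a by symmetry and carries the C7 carbon from the start as an ester. It pays for this with two steps to delete the C5 oxygen.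

**Alternative 3:** C8a–O1, C4a–C4 and O1–C2 are cut. Fluoride would unmask a 3-bromoaryne from the ortho-silylaryl triflate A6, the carbonyl group of 2 would add across it, the benzoxete would open to a quinone methide, and oxa-6π closure would give the bromochromene A7.
- For: three bonds and the ring form in one operation without any phenol. The inductive effect of bromine directs the oxygen to the remote aryne carbon. The bromine plays the same traceless role at C5 as the hydroxyl of the chosen route and needs one step for its removal instead of two, so on that point it is stronger.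
- Against: A6 is a tetrasubstituted arene with four different groups in fixed positions and needs several steps of its own. The enal 2 can also react with arynes by ene or (4+2) pathways, and carbonyl (2+2) additions to arynes usually need the carbonyl partner in large excess.
- Comparison: the chosen strategy reaches the same kind of 5-substituted chromene in one step from two commercial compounds.

Key step: step 1

Assumption: the single stereocentre of the target is read from its structure as (3S), and the route is drawn for that enantiomer.

## Route

Step 1
Reactants: 1 methyl 3,5-dihydroxybenzoate; 2 3-methylbut-2-enal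
Product: 4 methyl 5-hydroxy-2,2-dimethyl-2H-chromene-7-carboxylate, via ortho-quinone methide 3 (not isolated)
Conditions: ethylenediammonium diacetate (20 mol%), 2 (1.3 equiv), toluene, 110 °C
Reagents that add atoms: none
Why: The amine salt turns 2 into an iminium ion, which is attacked by the carbon of 1 between the two hydroxyls (the future C4a) in a Knoevenagel/Mannich-type C-alkylation that forms C4a–C4; loss of the amine gives the ortho-quinone methide 3. Ring B then closes by a thermal, disrotatory oxa-6π electrocyclisation of the 1-oxatriene of 3, forming O1–C2 and restoring the aromaticity of ring A. The closest known reaction type is the amine-salt-mediated formal (3+3) chromenylation of resorcinols with α,β-unsaturated aldehydes. No stereocentre is formed, because C2 carries two methyl groups. The step needs site selectivity between the carbon flanked by both hydroxyls and the two carbons beside the ester; all three are ortho or para to two hydroxyls, but the flanked carbon can use either oxygen for the elimination and for ring closure, whereas attack beside the ester is crowded by the coplanar CO2Me group and would twist it out of conjugation. Because 1 is symmetric, both oxygens lead to the same chromene, so the position of O1 is not in question. A second annulation of 4 is disfavoured, since its only remaining activated carbon (C6) lies between the hydroxyl and the ester.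

Step 2
Reactants: 4 methyl 5-hydroxy-2,2-dimethyl-2H-chromene-7-carboxylate
Product: 5 methyl 2,2-dimethyl-5-{[(trifluoromethyl)sulfonyl]oxy}-2H-chromene-7-carboxylate
Conditions: Tf2O, pyridine, CH2Cl2, 0 °C
Reagents that add atoms: trifluoromethanesulfonic anhydride (Tf2O), O=S(=O)(OS(=O)(=O)C(F)(F)F)C(F)(F)F
Why: O-Sulfonylation of the unhindered C5 phenol; the chromene alkene and the ester are inert to Tf2O/pyridine at 0 °C.

Step 3
Reactants: 5 methyl 2,2-dimethyl-5-{[(trifluoromethyl)sulfonyl]oxy}-2H-chromene-7-carboxylate
Product: 6 methyl 2,2-dimethyl-2H-chromene-7-carboxylate
Conditions: Pd(OAc)2 (5 mol%), 1,3-bis(diphenylphosphino)propane (6 mol%), Et3N, HCO2H, DMF, 70 °C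
Reagents that add atoms: none
Why: Palladium-catalysed transfer hydrogenolysis of an aryl triflate: oxidative addition of zerovalent palladium into C5–OTf, exchange of triflate for formate, loss of CO2 and C–H reductive elimination. The homogeneous phosphine catalyst should not reduce the styrenic C3=C4 bond or the ester.

Step 4
Reactants: 6 methyl 2,2-dimethyl-2H-chromene-7-carboxylate
Product: 7 methyl (3S,4S)-3,4-epoxy-2,2-dimethylchroman-7-carboxylate
Conditions: (S,S)-(salen)MnCl {chloro[(S,S)-N,N'-bis(3,5-di-tert-butylsalicylidene)cyclohexane-1,2-diaminato]manganese} (3 mol%), 4-phenylpyridine N-oxide (0.2 equiv), aq. NaOCl (pH 11.3), CH2Cl2, 0 °C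
Reagents that add atoms: sodium hypochlorite, [Na+].[O-]Cl
Why: Jacobsen epoxidation; hypochlorite oxidises the trivalent manganese complex to an oxo-manganese species that transfers oxygen to the cis, aryl-conjugated C3=C4 bond, the best substrate class for this catalyst. The alkene approaches side-on over the diamine bridge with ring A turned away from the tert-butyl groups, and the (S,S) ligand is the one that delivers oxygen to the face giving the (3S,4S) epoxide (the same face as in the known (1S,2R)-indene oxide case). The electron-poor ring A makes the epoxide less prone to acid opening during isolation.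

Step 5
Reactants: 7 methyl (3S,4S)-3,4-epoxy-2,2-dimethylchroman-7-carboxylate
Product: 8 (3S)-7-(hydroxymethyl)-2,2-dimethylchroman-3-ol
Conditions: LiAlH4, THF, 0 °C to rt
Reagents that add atoms: none
Why: Hydride opens the epoxide by SN2 attack at the benzylic C4, because C3 is shielded by the adjacent quaternary C2, and the same reagent reduces the ester to the primary alcohol. The C3–O bond is not broken, so C3 keeps its configuration and becomes the (3S) carbinol.

Step 6
Reactants: 8 (3S)-7-(hydroxymethyl)-2,2-dimethylchroman-3-ol
Product: 9 (3S)-7-(bromomethyl)-2,2-dimethylchroman-3-ol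
Conditions: CBr4 (1.1 equiv), PPh3 (1.1 equiv), CH2Cl2, 0 °C
Reagents that add atoms: carbon tetrabromide, BrC(Br)(Br)Br
Why: Appel reaction; the primary benzylic alkoxyphosphonium ion is displaced by bromide quickly, whereas the secondary C3 hydroxyl next to the quaternary C2 cannot undergo SN2 displacement and is recovered as the alcohol on work-up.

Step 7
Reactants: 9 (3S)-7-(bromomethyl)-2,2-dimethylchroman-3-ol
Product: 10 {[(3S)-7-(bromomethyl)-2,2-dimethylchroman-3-yl]oxy}triethylsilane
Conditions: TESOTf, 2,6-lutidine, CH2Cl2, −78 to 0 °C
Reagents that add atoms: triethylsilyl trifluoromethanesulfonate (TESOTf), CC[Si](CC)(CC)OS(=O)(=O)C(F)(F)F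
Why: Silylation of the hindered secondary alcohol with the silyl triflate; the hindered, weakly nucleophilic base does not alkylate the benzylic bromide at low temperature. The silyl ether removes the only acidic hydrogen that could quench the later organozinc reagent.

Step 8
Reactants: 11 2,3-dibromomaleimide (1.5 equiv); 12 (4-hydroxyphenyl)boronic acid
Product: 13 3-bromo-4-(4-hydroxyphenyl)-1H-pyrrole-2,5-dione
Conditions: Pd(PPh3)4 (5 mol%), K2CO3, 1,4-dioxane/H2O, 70 °C
Reagents that add atoms: none
Why: Suzuki–Miyaura mono-arylation of a symmetric vinylic dibromide. After the first coupling the electron-rich aryl group (a phenoxide in the basic medium) deactivates the remaining C–Br bond towards zerovalent palladium, and the excess of 11 further limits double arylation. The imide is present as its anion, which disfavours hydroxide or phenoxide addition–elimination and ring opening.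

Step 9
Reactants: 13 3-bromo-4-(4-hydroxyphenyl)-1H-pyrrole-2,5-dione
Product: 14 tert-butyl 3-bromo-4-{4-[(tert-butoxycarbonyl)oxy]phenyl}-2,5-dioxo-2,5-dihydro-1H-pyrrole-1-carboxylate
Conditions: Boc2O (2.5 equiv), DMAP (10 mol%), MeCN, rt
Reagents that add atoms: di-tert-butyl dicarbonate (Boc2O), CC(C)(C)OC(=O)OC(=O)OC(C)(C)C
Why: DMAP-catalysed acylation converts the imide N–H into the N-Boc imide and the phenol into its tert-butyl carbonate in one operation. Both acidic hydrogens that would protonate a benzylzinc reagent are removed, and both groups are acid-labile.

Step 10
Reactants: 10 {[(3S)-7-(bromomethyl)-2,2-dimethylchroman-3-yl]oxy}triethylsilane; 14 tert-butyl 3-bromo-4-{4-[(tert-butoxycarbonyl)oxy]phenyl}-2,5-dioxo-2,5-dihydro-1H-pyrrole-1-carboxylate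
Product: 16 tert-butyl 3-{4-[(tert-butoxycarbonyl)oxy]phenyl}-4-{[(3S)-2,2-dimethyl-3-(triethylsilyloxy)chroman-7-yl]methyl}-2,5-dioxo-2,5-dihydro-1H-pyrrole-1-carboxylate, via benzylzinc bromide 15 (not isolated)
Conditions: Zn dust, LiCl, THF, 0 °C to rt; then 14, Pd(PPh3)4 (5 mol%), THF, 0 °C to rt
Reagents that add atoms: none
Why: LiCl-assisted insertion of zinc into the benzylic C–Br bond gives 15, and a Negishi coupling follows: oxidative addition of zerovalent palladium into the electron-poor vinylic C–Br bond of 14, transmetalation from zinc, and reductive elimination to form CH2–C3'. The silyl ether, the carbonate and the N-Boc imide are not attacked by a benzylzinc halide at room temperature, and C3 is not involved.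

Step 11
Reactants: 16 tert-butyl 3-{4-[(tert-butoxycarbonyl)oxy]phenyl}-4-{[(3S)-2,2-dimethyl-3-(triethylsilyloxy)chroman-7-yl]methyl}-2,5-dioxo-2,5-dihydro-1H-pyrrole-1-carboxylate
Product: 17 asperimide C, 3-{[(3S)-3-hydroxy-2,2-dimethylchroman-7-yl]methyl}-4-(4-hydroxyphenyl)-1H-pyrrole-2,5-dione
Conditions: TFA/CH2Cl2/H2O (45:50:5), 0 °C to rt; NaHCO3 work-up
Reagents that add atoms: none
Why: Acidolysis cleaves the N-Boc group and the aryl tert-butyl carbonate by loss of the tert-butyl cation and CO2, and hydrolyses the triethylsilyl ether; water traps the cations. The maleimide, the tertiary aryl ether and the C3 stereocentre are stable to acid at room temperature, so the free maleimide is never exposed to base.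

## Compound list

1 | methyl 3,5-dihydroxybenzoate | COC(=O)c1cc(O)cc(O)c1 | starting material
2 | 3-methylbut-2-enal | CC(C)=CC=O | starting material
3 | methyl 5-hydroxy-4-(3-methylbut-2-en-1-ylidene)-3-oxocyclohexa-1,5-diene-1-carboxylate (ortho-quinone methide) | COC(=O)C1=CC(=O)C(=CC=C(C)C)C(O)=C1 | intermediate (not isolated)
4 | methyl 5-hydroxy-2,2-dimethyl-2H-chromene-7-carboxylate | CC1(C)C=Cc2c(O)cc(C(=O)OC)cc2O1 | intermediate
5 | methyl 2,2-dimethyl-5-{[(trifluoromethyl)sulfonyl]oxy}-2H-chromene-7-carboxylate | CC1(C)C=Cc2c(OS(=O)(=O)C(F)(F)F)cc(C(=O)OC)cc2O1 | intermediate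
6 | methyl 2,2-dimethyl-2H-chromene-7-carboxylate | CC1(C)C=Cc2ccc(C(=O)OC)cc2O1 | intermediate
7 | methyl (3S,4S)-3,4-epoxy-2,2-dimethylchroman-7-carboxylate | CC1(C)Oc2cc(C(=O)OC)ccc2[C@@H]3O[C@H]13 | intermediate
8 | (3S)-7-(hydroxymethyl)-2,2-dimethylchroman-3-ol | CC1(C)Oc2cc(CO)ccc2C[C@@H]1O | intermediate
9 | (3S)-7-(bromomethyl)-2,2-dimethylchroman-3-ol | CC1(C)Oc2cc(CBr)ccc2C[C@@H]1O | intermediate
10 | {[(3S)-7-(bromomethyl)-2,2-dimethylchroman-3-yl]oxy}triethylsilane | CC1(C)Oc2cc(CBr)ccc2C[C@@H]1O[Si](CC)(CC)CC | intermediate
11 | 2,3-dibromomaleimide (3,4-dibromo-1H-pyrrole-2,5-dione) | O=C1NC(=O)C(Br)=C1Br | starting material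
12 | (4-hydroxyphenyl)boronic acid | OB(O)c1ccc(O)cc1 | starting material
13 | 3-bromo-4-(4-hydroxyphenyl)-1H-pyrrole-2,5-dione | O=C1NC(=O)C(Br)=C1c1ccc(O)cc1 | intermediate
14 | tert-butyl 3-bromo-4-{4-[(tert-butoxycarbonyl)oxy]phenyl}-2,5-dioxo-2,5-dihydro-1H-pyrrole-1-carboxylate | CC(C)(C)OC(=O)Oc1ccc(cc1)C1=C(Br)C(=O)N(C(=O)OC(C)(C)C)C1=O | intermediate
15 | {[(3S)-2,2-dimethyl-3-(triethylsilyloxy)chroman-7-yl]methyl}zinc bromide | CC1(C)Oc2cc(C[Zn]Br)ccc2C[C@@H]1O[Si](CC)(CC)CC | intermediate (not isolated)
16 | tert-butyl 3-{4-[(tert-butoxycarbonyl)oxy]phenyl}-4-{[(3S)-2,2-dimethyl-3-(triethylsilyloxy)chroman-7-yl]methyl}-2,5-dioxo-2,5-dihydro-1H-pyrrole-1-carboxylate | CC1(C)Oc2cc(CC3=C(c4ccc(OC(=O)OC(C)(C)C)cc4)C(=O)N(C(=O)OC(C)(C)C)C3=O)ccc2C[C@@H]1O[Si](CC)(CC)CC | intermediate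
17 | asperimide C | CC1(C)Oc2cc(CC3=C(c4ccc(O)cc4)C(=O)NC3=O)ccc2C[C@@H]1O | target

## Step count and least certain steps

Total: 11 steps. Longest linear sequence: 9 steps (steps 1–7, 10 and 11, from 1); the maleimide branch is 2 steps (8 and 9).

**Step 1 (key step).**
- Most likely failure: loss of site selectivity, with the iminium ion attacking a carbon beside the ester instead of the carbon between the hydroxyls. C-alkylation of the ester-deactivated ring may also be sluggish, which leaves time for self-condensation of 2.
- Fallback: fix the site with a halogen instead of relying on the bias of the ring. It sets out from 2 and uses commercial methyl 4-bromo-3,5-dihydroxybenzoate F1 in place of 1. Protection with MOMCl and i-Pr2NEt gives methyl 4-bromo-3,5-bis(methoxymethoxy)benzoate F2. Bromine–magnesium exchange with i-PrMgCl·LiCl at −20 °C, helped by the two flanking ether groups and the para ester, gives [4-(methoxycarbonyl)-2,6-bis(methoxymethoxy)phenyl]magnesium chloride F3. F3 adds to the carbonyl group of 2 to give methyl 4-(1-hydroxy-3-methylbut-2-en-1-yl)-3,5-bis(methoxymethoxy)benzoate F4. HCl in MeOH then removes both acetals and ionises the carbinol to the same quinone methide 3, which closes to 4, where the route is rejoined.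

**Step 10.**
- Most likely failure: Wurtz-type homocoupling during zinc insertion into the reactive benzylic bromide, and uncatalysed attack of the benzylzinc reagent on the strongly electrophilic N-acyl bromomaleimide (conjugate addition at the aryl-bearing carbon, or transfer of the Boc group) in competition with the palladium cycle.
- Fallback: reverse the polarity so that no basic organometal meets the imide. From 14, Pd(PPh3)4-catalysed stannylation with hexamethylditin gives tert-butyl 3-{4-[(tert-butoxycarbonyl)oxy]phenyl}-2,5-dioxo-4-(trimethylstannyl)-2,5-dihydro-1H-pyrrole-1-carboxylate F5. A Stille coupling of F5 with the benzylic bromide 10 (Pd2(dba)3, AsPh3, CuI, DMF, 50 °C) under neutral conditions gives 16, where the route is rejoined.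

**Step 8.**
- Most likely failure: double arylation, and in the aqueous base addition–elimination of phenoxide or hydroxide at the bromine-bearing carbons or hydrolytic opening of the imide.
- Fallback: mask first and couple without water. From 11, Boc2O and DMAP give tert-butyl 3,4-dibromo-2,5-dioxo-2,5-dihydro-1H-pyrrole-1-carboxylate F6. F6 is coupled under anhydrous fluoride activation (Pd(PPh3)4, CsF, 1,4-dioxane, 60 °C) with one equivalent of commercial tert-butyl [4-(4,4,5,5-tetramethyl-1,3,2-dioxaborolan-2-yl)phenyl] carbonate F7 to give 14 directly, where the route is rejoined.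

**Step 5.**
- Most likely failure: erosion of enantiomeric purity. Aluminium-assisted ionisation of the benzylic C4–O bond (the cation is stabilised by O1 through ring A), followed by a 1,2-hydride shift, would give the achiral C3 ketone, and its reduction is not selective. Opening of the hindered epoxide may also be incomplete once the ester has been reduced.
- Fallback: separate the two reductions and open the epoxide without a Lewis acid. From 7, hydrogenolysis of the benzylic C4–O bond (H2, Pd/C, EtOAc) gives methyl (3S)-3-hydroxy-2,2-dimethylchroman-7-carboxylate F8. LiAlH4 reduction of the ester of F8 then gives 8, where the route is rejoined.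

## Further compounds

F1 | step 1 | methyl 4-bromo-3,5-dihydroxybenzoate | COC(=O)c1cc(O)c(Br)c(O)c1
F2 | step 1 | methyl 4-bromo-3,5-bis(methoxymethoxy)benzoate | COCOc1cc(C(=O)OC)cc(OCOC)c1Br
F3 | step 1 | [4-(methoxycarbonyl)-2,6-bis(methoxymethoxy)phenyl]magnesium chloride | COCOc1cc(C(=O)OC)cc(OCOC)c1[Mg]Cl
F4 | step 1 | methyl 4-(1-hydroxy-3-methylbut-2-en-1-yl)-3,5-bis(methoxymethoxy)benzoate | COCOc1cc(C(=O)OC)cc(OCOC)c1C(O)C=C(C)C
F5 | step 10 | tert-butyl 3-{4-[(tert-butoxycarbonyl)oxy]phenyl}-2,5-dioxo-4-(trimethylstannyl)-2,5-dihydro-1H-pyrrole-1-carboxylate | CC(C)(C)OC(=O)Oc1ccc(cc1)C1=C([Sn](C)(C)C)C(=O)N(C(=O)OC(C)(C)C)C1=O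
F6 | step 8 | tert-butyl 3,4-dibromo-2,5-dioxo-2,5-dihydro-1H-pyrrole-1-carboxylate | CC(C)(C)OC(=O)N1C(=O)C(Br)=C(Br)C1=O
F7 | step 8 | tert-butyl [4-(4,4,5,5-tetramethyl-1,3,2-dioxaborolan-2-yl)phenyl] carbonate | CC(C)(C)OC(=O)Oc1ccc(cc1)B1OC(C)(C)C(C)(C)O1
F8 | step 5 | methyl (3S)-3-hydroxy-2,2-dimethylchroman-7-carboxylate | CC1(C)Oc2cc(C(=O)OC)ccc2C[C@@H]1O
A1 | alternative 1 | tert-butyl{[(3S)-7-(3-{4-[(tert-butyldimethylsilyl)oxy]phenyl}prop-2-yn-1-yl)-2,2-dimethylchroman-3-yl]oxy}dimethylsilane | CC1(C)Oc2cc(CC#Cc3ccc(O[Si](C)(C)C(C)(C)C)cc3)ccc2C[C@@H]1O[Si](C)(C)C(C)(C)C
A2 | alternative 1 | 4-methoxybenzyl isocyanate | COc1ccc(CN=C=O)cc1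
A3 | alternative 1 | N-(4-methoxybenzyl), bis(tert-butyldimethylsilyl)-protected asperimide C | CC1(C)Oc2cc(CC3=C(c4ccc(O[Si](C)(C)C(C)(C)C)cc4)C(=O)N(Cc4ccc(OC)cc4)C3=O)ccc2C[C@@H]1O[Si](C)(C)C(C)(C)C
A4 | alternative 2 | 1-bromo-3-[(2-methylbut-3-yn-2-yl)oxy]benzene | C#CC(C)(C)Oc1cccc(Br)c1
A5 | alternative 2 | 7-bromo-2,2-dimethylchroman-3-one | CC1(C)Oc2cc(Br)ccc2CC1=O
A6 | alternative 3 | 3-bromo-5-{[(triisopropylsilyl)oxy]methyl}-2-(trimethylsilyl)phenyl trifluoromethanesulfonate | C[Si](C)(C)c1c(Br)cc(CO[Si](C(C)C)(C(C)C)C(C)C)cc1OS(=O)(=O)C(F)(F)F
A7 | alternative 3 | 5-bromo-2,2-dimethyl-7-[(triisopropylsilyloxy)methyl]-2H-chromene | CC1(C)C=Cc2c(Br)cc(CO[Si](C(C)C)(C(C)C)C(C)C)cc2O1
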